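Retrosynthetic cuts: C4–C3 and C10–C11 (two sp3–sp2 couplings with Z-iodoalkenols), the lactone bond C23–O22, the pair C16–O22/C20–O21 (singlet oxygen), C16=C18 (metathesis), C6–C20 (malonate alkylation) and O7–C6 (O–H insertion).
Forward order: the oxepine ring closes by metathesis, the 1,2-dioxine ring by (4+2) addition of O2, and the lactone bridge after O–O cleavage; the C8 chain (Negishi) and the C6 chain (Suzuki–Miyaura) are joined last.
Enabling feature: O22 on C16 and the hydroxyl O21 on C20 are cis-1,4 oxygens on one face of the oxepane ring (C6, O7, C8, C16, C18, C19, C20), i.e. the reduced endoperoxide of a C16=C18–C19=C20 ring diene.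
Stereochemistry: C8 from a Sharpless kinetic resolution; C16 and C20 from singlet oxygen adding anti to the C8 substituent; C6 when O22 lactonises onto the syn ester of an achiral malonate; both Z alkenes from stereodefined iodoalkenols coupled with retention.

Key step: step 10

Remark: atom labels C1 to O26 follow the order of the atoms in the target SMILES; the C6 esters are carried as benzyl esters and the C10 oxygen as a TBS ether; 1, 2, 5, 8, 15, 27 and 33 are taken as purchased.

Step 1
Reactants: 1 3-[(tert-butyldimethylsilyl)oxy]propanal; 2 isopropenylmagnesium bromide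
Product: 3 rac-5-[(tert-butyldimethylsilyl)oxy]-2-methylpent-1-en-3-ol
Conditions: 2 (1.2 equiv), THF, −78 °C to 0 °C; aq. NH4Cl
Reagents that add atoms: none
Why: Grignard 1,2-addition of the alkenylmagnesium reagent to the unhindered aldehyde is fast at low temperature and gives the allylic carbinol as a racemate, the C8 configuration being sorted out in the next step.

Step 2
Reactants: 3 rac-5-[(tert-butyldimethylsilyl)oxy]-2-methylpent-1-en-3-ol
Product: 4 (3S)-5-[(tert-butyldimethylsilyl)oxy]-2-methylpent-1-en-3-ol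
Conditions: Ti(OiPr)4, D-(−)-diisopropyl tartrate, t-BuOOH (0.6 equiv), 4 Å MS, CH2Cl2, −20 °C
Reagents that add atoms: none
Why: In this Sharpless kinetic resolution of a secondary allylic alcohol the titanium–D-(−)-tartrate–hydroperoxide complex epoxidises the (R)-enantiomer much faster, so the (S)-alcohol (C8 of the target) should be recovered in high enantiomeric purity at slightly over half conversion.

Step 3
Reactants: 5 dibenzyl malonate
Product: 6 dibenzyl 2-diazomalonate
Conditions: 4-acetamidobenzenesulfonyl azide, Et3N, MeCN, 0 °C to rt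
Reagents that add atoms: 4-acetamidobenzenesulfonyl azide, CC(=O)Nc1ccc(cc1)S(=O)(=O)N=[N+]=[N-]
Why: Regitz diazo transfer from a sulfonyl azide to an active methylene compound is the standard route to diazomalonates.

Step 4
Reactants: 4 (3S)-5-[(tert-butyldimethylsilyl)oxy]-2-methylpent-1-en-3-ol; 6 dibenzyl 2-diazomalonate
Product: 7 dibenzyl 2-{[(3S)-5-[(tert-butyldimethylsilyl)oxy]-2-methylpent-1-en-3-yl]oxy}malonate
Conditions: Rh2(OAc)4 (1 mol%), PhH, 80 °C, slow addition of 6
Reagents that add atoms: none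
Why: Rh2(OAc)4 turns the diazomalonate into an electrophilic carbenoid whose O–H insertion into a secondary alcohol (oxonium ylide, then proton transfer) outruns cyclopropanation and [2,3]-shift, forming the O7–C6 ether bond without touching the C8 stereocentre.

Step 5
Reactants: 7 dibenzyl alkoxymalonate (ether of 4); 8 2-bromo-N-methoxy-N-methylacetamide
Product: 9 dibenzyl 2-{[(3S)-5-[(tert-butyldimethylsilyl)oxy]-2-methylpent-1-en-3-yl]oxy}-2-{2-[methoxy(methyl)amino]-2-oxoethyl}malonate
Conditions: Cs2CO3, DMF, 0 °C to rt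
Reagents that add atoms: none
Why: The alkoxymalonate C–H is acidic enough for Cs2CO3 and its soft enolate should displace bromide from the α-bromo amide in an SN2 malonate alkylation, creating the fully substituted but still achiral C6 and the C6–C20 bond.

Step 6
Reactants: 9 Weinreb amide of the C6-alkylated malonate
Product: 10 dibenzyl 2-{[(3S)-5-[(tert-butyldimethylsilyl)oxy]-2-methylpent-1-en-3-yl]oxy}-2-(2-oxobut-3-en-1-yl)malonate
Conditions: CH2=CHMgBr (1.3 equiv), THF, −78 °C to −20 °C; cold 1 M HCl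
Reagents that add atoms: vinylmagnesium bromide, C=C[Mg]Br
Why: In this Weinreb ketone synthesis the N-methoxy-N-methylamide forms a stable five-membered magnesium chelate with the vinyl Grignard reagent at low temperature, faster than attack on the two benzyl esters shielded by the quaternary C6, and releases the vinyl ketone (C19=O, C18) only on acidic quench.

Step 7
Reactants: 10 vinyl ketone with isopropenyl ether
Product: 11 dibenzyl (7S)-7-{2-[(tert-butyldimethylsilyl)oxy]ethyl}-6-methyl-4-oxo-3,4-dihydrooxepine-2,2(7H)-dicarboxylate (ring enone, C16=C18–C19=O)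
Conditions: second-generation Hoveyda–Grubbs catalyst, RuCl2(H2IMes)(=CH–C6H4-2-OiPr) (5 mol%), PhMe (2 mM), 80 °C
Reagents that add atoms: none
Why: Ring-closing olefin metathesis between a vinyl ketone and a 1,1-disubstituted alkene, helped by the gem-diester (Thorpe–Ingold effect) and the loss of ethene, is a known way to β-methyl cycloalkenones and should close the seven-membered ring with C16=C18 necessarily cis in the ring.

Step 8
Reactants: 11 ring enone
Product: 13 dibenzyl (7S)-7-{2-[(tert-butyldimethylsilyl)oxy]ethyl}-6-methyl-4-{[(trifluoromethyl)sulfonyl]oxy}oxepine-2,2(7H)-dicarboxylate (dienyl triflate), via potassium dienolate 12 (not isolated)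
Conditions: KN(SiMe3)2, THF, −78 °C; then PhNTf2, −78 °C to −40 °C
Reagents that add atoms: N-phenylbis(trifluoromethanesulfonimide), O=S(=O)(N(c1ccccc1)S(=O)(=O)C(F)(F)F)C(F)(F)F
Why: Kinetic deprotonation of an enone with a hindered amide base at −78 °C occurs at the α′ carbon (C20) and not at the γ positions, and O-sulfonylation of the cross-conjugated dienolate gives the 2-triflyloxy-1,3-diene as in standard enol triflate formation.

Step 9
Reactants: 13 dienyl triflate
Product: 14 dibenzyl (7S)-7-{2-[(tert-butyldimethylsilyl)oxy]ethyl}-6-methyloxepine-2,2(7H)-dicarboxylate (2,7-dihydrooxepine diene C16=C18–C19=C20)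
Conditions: Pd(OAc)2 (5 mol%), PPh3, HCO2H, Et3N, DMF, 60 °C
Reagents that add atoms: none
Why: Palladium-catalysed formate reduction of alkenyl triflates (oxidative addition, formate exchange, decarboxylation, reductive elimination) replaces OTf by H without moving the double bonds and tolerates esters and silyl ethers.

Step 10
Reactants: 14 2,7-dihydrooxepine diene; 15 dioxygen
Product: 16 dibenzyl (1R,2S,5S)-2-{2-[(tert-butyldimethylsilyl)oxy]ethyl}-1-methyl-3,6,7-trioxabicyclo[3.2.2]non-8-ene-4,4-dicarboxylate (endoperoxide)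
Conditions: O2, tetraphenylporphyrin (1 mol%), visible light, CH2Cl2, −78 °C
Reagents that add atoms: none
Why: Photosensitised singlet oxygen should add to the s-cis diene C16=C18–C19=C20 held in the oxepine ring in a concerted suprafacial (4+2) cycloaddition, the reaction type known for cyclohexa- and cyclohepta-1,3-dienes. The new 1,2-dioxine ring (C16, C18, C19, C20, O21, O22) closes by cycloaddition with both C–O bonds formed on one face in a single event, so O22 on C16 and O21 on C20 are necessarily cis. Their configuration relative to C8 follows from facial selection: the C8 side chain sits pseudo-equatorial, because a pseudo-axial position would place it 1,3-diaxial to an ester across O7, and oxygen approaches the open end of the diene from the face that carries C8–H, away from the O7 flap. C6 bears two identical esters and is not a stereocentre, so C8 is the only control element and no mismatched pairing can arise. Preference for (4+2) addition over the ene reaction is expected because the diene is locked s-cis and no other electron-rich alkene is present, the side-chain alkenes being deliberately absent at this stage.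

Step 11
Reactants: 16 unsaturated endoperoxide
Product: 17 dibenzyl (1R,2S,5S)-2-{2-[(tert-butyldimethylsilyl)oxy]ethyl}-1-methyl-3,6,7-trioxabicyclo[3.2.2]nonane-4,4-dicarboxylate (saturated endoperoxide)
Conditions: KO2CN=NCO2K, AcOH, MeOH/CH2Cl2, 0 °C to rt
Reagents that add atoms: none
Why: Diimide, released from the azodicarboxylate by acetic acid, transfers two hydrogens in a concerted syn fashion to the strained cis-disubstituted C18=C19 bond and, unlike catalytic hydrogenation, leaves the O–O bond and the benzyl esters intact.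

Step 12
Reactants: 17 saturated endoperoxide
Product: 19 benzyl (1S,2S,5R,9S)-9-{2-[(tert-butyldimethylsilyl)oxy]ethyl}-2-hydroxy-5-methyl-7-oxo-6,8-dioxabicyclo[3.2.2]nonane-1-carboxylate (hydroxy lactone), via cis-1,4-diol 18 (not isolated)
Conditions: Zn dust, AcOH, CH2Cl2, 0 °C to rt; filter; then camphorsulfonic acid (10 mol%), PhMe, 80 °C
Reagents that add atoms: none
Why: Zinc in acetic acid reduces the O–O bond with both C–O bonds untouched to give the cis-1,4-diol, and under acid catalysis only the tertiary C16 hydroxyl (O22) can reach an ester, the one on its own face, through a six-membered transition state (the C20 hydroxyl could only form a β-lactone), so this intramolecular transesterification should set C6 as required.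

Step 13
Reactants: 19 hydroxy lactone
Product: 20 benzyl (1S,2S,5R,9S)-2-[(tert-butyldimethylsilyl)oxy]-9-{2-[(tert-butyldimethylsilyl)oxy]ethyl}-5-methyl-7-oxo-6,8-dioxabicyclo[3.2.2]nonane-1-carboxylate
Conditions: TBSOTf (2.5 equiv), 2,6-lutidine, CH2Cl2, 0 °C
Reagents that add atoms: tert-butyldimethylsilyl trifluoromethanesulfonate, CC(C)(C)[Si](C)(C)OS(=O)(=O)C(F)(F)F
Why: The silyl triflate with 2,6-lutidine silylates even a hindered secondary alcohol, blocks the β-hydroxy carbonyl unit against retro-aldol cleavage in the basic steps ahead and would also restore any primary silyl ether lost in step 12.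

Step 14
Reactants: 20 bis-silylated lactone benzyl ester
Product: 21 (1S,2S,5R,9S)-2-[(tert-butyldimethylsilyl)oxy]-9-{2-[(tert-butyldimethylsilyl)oxy]ethyl}-5-methyl-7-oxo-6,8-dioxabicyclo[3.2.2]nonane-1-carboxylic acid
Conditions: H2 (1 atm), Pd/C (10%), EtOAc, rt
Reagents that add atoms: none
Why: Hydrogenolysis of a benzyl ester over Pd/C is clean at this stage because the molecule holds no alkene, and the lactone and the silyl ethers are inert in ethyl acetate.

Step 15
Reactants: 21 lactone carboxylic acid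
Product: 22 (1R,2S,5R,9S)-2-[(tert-butyldimethylsilyl)oxy]-9-{2-[(tert-butyldimethylsilyl)oxy]ethyl}-1-(hydroxymethyl)-5-methyl-6,8-dioxabicyclo[3.2.2]nonan-7-one
Conditions: BH3·SMe2, THF, 0 °C to rt; MeOH
Reagents that add atoms: none
Why: Borane reduces a free carboxylic acid through its acyloxyborane much faster than it attacks a lactone or a silyl ether, the classical chemoselective acid-to-alcohol reduction, and so turns the carboxyl carbon into C5.

Step 16
Reactants: 22 primary alcohol (C5–OH)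
Product: 23 (1S,2S,5R,9S)-2-[(tert-butyldimethylsilyl)oxy]-9-{2-[(tert-butyldimethylsilyl)oxy]ethyl}-5-methyl-7-oxo-6,8-dioxabicyclo[3.2.2]nonane-1-carbaldehyde
Conditions: Dess–Martin periodinane, NaHCO3, CH2Cl2, rt
Reagents that add atoms: none
Why: Dess–Martin oxidation converts the neopentyl primary alcohol into the aldehyde under buffered neutral conditions, and the aldehyde cannot epimerise because C6 is fully substituted.

Step 17
Reactants: 23 aldehyde (C5)
Product: 24 (1R,2S,5R,9S)-2-[(tert-butyldimethylsilyl)oxy]-9-{2-[(tert-butyldimethylsilyl)oxy]ethyl}-1-ethenyl-5-methyl-6,8-dioxabicyclo[3.2.2]nonan-7-one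
Conditions: Ph3PCH3Br, KN(SiMe3)2, THF, 0 °C; then 23, −78 °C to 0 °C
Reagents that add atoms: methyltriphenylphosphonium bromide, C[P+](c1ccccc1)(c1ccccc1)c1ccccc1.[Br-]
Why: Wittig methylenation with the non-stabilised ylide is fast on an aldehyde at low temperature, well before the hindered lactone carbonyl can react, and provides the C5=C4 vinyl group needed for hydroboration.

Step 18
Reactants: 24 vinyl lactone with two silyl ethers
Product: 25 (1R,2S,5R,9S)-2-[(tert-butyldimethylsilyl)oxy]-1-ethenyl-9-(2-hydroxyethyl)-5-methyl-6,8-dioxabicyclo[3.2.2]nonan-7-one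
Conditions: camphorsulfonic acid (10 mol%), MeOH/CH2Cl2 (1:1), 0 °C
Reagents that add atoms: none
Why: Acid-catalysed methanolysis removes a primary tert-butyldimethylsilyl ether far faster than the hindered secondary one at C20, a standard selective desilylation.

Step 19
Reactants: 25 primary alcohol (C10–OH)
Product: 26 (1R,2S,5R,9S)-2-[(tert-butyldimethylsilyl)oxy]-1-ethenyl-9-(2-iodoethyl)-5-methyl-6,8-dioxabicyclo[3.2.2]nonan-7-one
Conditions: I2, PPh3, imidazole, CH2Cl2, 0 °C to rt
Reagents that add atoms: iodine, II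
Why: Appel-type iodination converts the unhindered primary alcohol into the iodide by SN2 displacement of the oxyphosphonium group without affecting the vinyl group or the lactone.

Step 20
Reactants: 27 but-2-yn-1-ol
Product: 29 (2Z)-3-iodobut-2-en-1-ol, via alkenylaluminate 28 (not isolated)
Conditions: NaAlH2(OCH2CH2OCH3)2, THF, 0 °C to rt; then I2, −78 °C to 0 °C
Reagents that add atoms: iodine, II
Why: Hydroxyl-directed trans-hydroalumination of the propargylic alcohol delivers hydride to C2 and aluminium to C3 within a five-membered alkoxyaluminate, and iodinolysis with retention gives the Z-iodoalkenol in which iodine is cis to CH2OH.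

Step 21
Reactants: 29 (2Z)-3-iodobut-2-en-1-ol
Product: 30 tert-butyl{[(2Z)-3-iodobut-2-en-1-yl]oxy}dimethylsilane
Conditions: TBSCl, imidazole, CH2Cl2, rt
Reagents that add atoms: tert-butyldimethylsilyl chloride, CC(C)(C)[Si](C)(C)Cl
Why: Standard silylation of a primary alcohol with the silyl chloride and imidazole is needed so that the organozinc partner is not protonated.

Step 22
Reactants: 26 primary iodide; 30 silylated Z-iodoalkenol
Product: 32 (1R,2S,5R,9S)-2-[(tert-butyldimethylsilyl)oxy]-9-[(3Z)-5-[(tert-butyldimethylsilyl)oxy]-3-methylpent-3-en-1-yl]-1-ethenyl-5-methyl-6,8-dioxabicyclo[3.2.2]nonan-7-one, via alkylzinc iodide 31 (not isolated)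
Conditions: Zn dust (activated with BrCH2CH2Br, Me3SiCl), DMA, 40 °C; then 30, PdCl2(dppf) (5 mol%), THF, rt to 40 °C
Reagents that add atoms: none
Why: Direct zinc insertion into the primary C–I bond gives an alkylzinc iodide that tolerates the lactone and silyl ethers, and its Negishi cross-coupling with the alkenyl iodide forms C10–C11 with retention of alkene geometry, so that C10 ends up cis to C14 (Z).

Step 23
Reactants: 33 prop-2-yn-1-ol
Product: 35 (2Z)-3-iodo-2-methylprop-2-en-1-ol, via alkenylmagnesium chelate 34 (not isolated)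
Conditions: CH3MgBr (2.5 equiv), CuI (10 mol%), THF, −10 °C to rt; then I2, −10 °C
Reagents that add atoms: methylmagnesium bromide, C[Mg]Br; iodine, II
Why: Copper-catalysed anti-carbomagnesiation of propargyl alcohol places the methyl group on the internal carbon and magnesium on the terminal carbon within an alkoxide chelate, and iodinolysis with retention gives the Z-iodoalkenol with iodine cis to CH2OH.

Step 24
Reactants: 32 vinyl lactone carrying the C8 chain; 35 (2Z)-3-iodo-2-methylprop-2-en-1-ol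
Product: 37 (1R,2S,5R,9S)-2-[(tert-butyldimethylsilyl)oxy]-9-[(3Z)-5-[(tert-butyldimethylsilyl)oxy]-3-methylpent-3-en-1-yl]-1-[(3Z)-5-hydroxy-4-methylpent-3-en-1-yl]-5-methyl-6,8-dioxabicyclo[3.2.2]nonan-7-one, via B-alkyl-9-BBN 36 (not isolated)
Conditions: 9-BBN, THF, rt; then 35, PdCl2(dppf) (5 mol%), AsPh3, Cs2CO3, DMF/H2O, rt
Reagents that add atoms: none
Why: 9-BBN hydroborates the monosubstituted vinyl group at its terminal carbon and ignores the trisubstituted alkene, and the B-alkyl Suzuki–Miyaura coupling with the alkenyl iodide forms C4–C3 with retention of the Z geometry under conditions mild enough for the lactone and the free allylic alcohol.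

Step 25
Reactants: 37 bis-silyl ether of the target
Product: 38 (1R,2S,5R,9S)-2-hydroxy-1-[(3Z)-5-hydroxy-4-methylpent-3-en-1-yl]-9-[(3Z)-5-hydroxy-3-methylpent-3-en-1-yl]-5-methyl-6,8-dioxabicyclo[3.2.2]nonan-7-one (CNP0105745.1)
Conditions: HF·pyridine, pyridine, THF, 0 °C to rt
Reagents that add atoms: none
Why: Fluoride cleaves both silyl ethers through pentacoordinate silicon under buffered, mildly acidic conditions that should leave the lactone, the β-hydroxy lactone unit and the allylic alcohols untouched.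

Compound list
1 | 3-[(tert-butyldimethylsilyl)oxy]propanal | O=CCCO[Si](C)(C)C(C)(C)C | starting material
2 | isopropenylmagnesium bromide | CC(=C)[Mg]Br | starting material
3 | rac-5-[(tert-butyldimethylsilyl)oxy]-2-methylpent-1-en-3-ol | C=C(C)C(O)CCO[Si](C)(C)C(C)(C)C | intermediate
4 | (3S)-5-[(tert-butyldimethylsilyl)oxy]-2-methylpent-1-en-3-ol | C=C(C)[C@@H](O)CCO[Si](C)(C)C(C)(C)C | intermediate
5 | dibenzyl malonate | O=C(CC(=O)OCc1ccccc1)OCc1ccccc1 | starting material
6 | dibenzyl 2-diazomalonate | [N-]=[N+]=C(C(=O)OCc1ccccc1)C(=O)OCc1ccccc1 | intermediate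
7 | dibenzyl 2-{[(3S)-5-[(tert-butyldimethylsilyl)oxy]-2-methylpent-1-en-3-yl]oxy}malonate | O=C(OCc1ccccc1)C(O[C@@H](CCO[Si](C)(C)C(C)(C)C)C(C)=C)C(=O)OCc1ccccc1 | intermediate
8 | 2-bromo-N-methoxy-N-methylacetamide | CON(C)C(=O)CBr | starting material
9 | dibenzyl 2-{[(3S)-5-[(tert-butyldimethylsilyl)oxy]-2-methylpent-1-en-3-yl]oxy}-2-{2-[methoxy(methyl)amino]-2-oxoethyl}malonate | O=C(OCc1ccccc1)C(CC(=O)N(C)OC)(O[C@@H](CCO[Si](C)(C)C(C)(C)C)C(C)=C)C(=O)OCc1ccccc1 | intermediate
10 | dibenzyl 2-{[(3S)-5-[(tert-butyldimethylsilyl)oxy]-2-methylpent-1-en-3-yl]oxy}-2-(2-oxobut-3-en-1-yl)malonate | O=C(OCc1ccccc1)C(CC(=O)C=C)(O[C@@H](CCO[Si](C)(C)C(C)(C)C)C(C)=C)C(=O)OCc1ccccc1 | intermediate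
11 | dibenzyl (7S)-7-{2-[(tert-butyldimethylsilyl)oxy]ethyl}-6-methyl-4-oxo-3,4-dihydrooxepine-2,2(7H)-dicarboxylate | O=C(OCc1ccccc1)C2(C(=O)OCc3ccccc3)O[C@@H](CCO[Si](C)(C)C(C)(C)C)C(C)=CC(=O)C2 | intermediate
12 | potassium (7S)-2,2-bis(benzyloxycarbonyl)-7-{2-[(tert-butyldimethylsilyl)oxy]ethyl}-6-methyl-2,7-dihydrooxepin-4-olate (dienolate, not isolated) | [O-]C1=CC(C(=O)OCc2ccccc2)(C(=O)OCc3ccccc3)O[C@@H](CCO[Si](C)(C)C(C)(C)C)C(C)=C1.[K+] | intermediate
13 | dibenzyl (7S)-7-{2-[(tert-butyldimethylsilyl)oxy]ethyl}-6-methyl-4-{[(trifluoromethyl)sulfonyl]oxy}oxepine-2,2(7H)-dicarboxylate | O=C(OCc1ccccc1)C2(C(=O)OCc3ccccc3)O[C@@H](CCO[Si](C)(C)C(C)(C)C)C(C)=CC(OS(=O)(=O)C(F)(F)F)=C2 | intermediate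
14 | dibenzyl (7S)-7-{2-[(tert-butyldimethylsilyl)oxy]ethyl}-6-methyloxepine-2,2(7H)-dicarboxylate | O=C(OCc1ccccc1)C2(C(=O)OCc3ccccc3)O[C@@H](CCO[Si](C)(C)C(C)(C)C)C(C)=CC=C2 | intermediate
15 | dioxygen (used as sensitised singlet oxygen) | O=O | starting material
16 | dibenzyl (1R,2S,5S)-2-{2-[(tert-butyldimethylsilyl)oxy]ethyl}-1-methyl-3,6,7-trioxabicyclo[3.2.2]non-8-ene-4,4-dicarboxylate | O=C(OCc1ccccc1)C2(C(=O)OCc3ccccc3)O[C@@H](CCO[Si](C)(C)C(C)(C)C)[C@@]4(C)C=C[C@@H]2OO4 | intermediate
17 | dibenzyl (1R,2S,5S)-2-{2-[(tert-butyldimethylsilyl)oxy]ethyl}-1-methyl-3,6,7-trioxabicyclo[3.2.2]nonane-4,4-dicarboxylate | O=C(OCc1ccccc1)C2(C(=O)OCc3ccccc3)O[C@@H](CCO[Si](C)(C)C(C)(C)C)[C@@]4(C)CC[C@@H]2OO4 | intermediate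
18 | dibenzyl (3S,6R,7S)-7-{2-[(tert-butyldimethylsilyl)oxy]ethyl}-3,6-dihydroxy-6-methyloxepane-2,2-dicarboxylate (not isolated) | O=C(OCc1ccccc1)C2(C(=O)OCc3ccccc3)O[C@@H](CCO[Si](C)(C)C(C)(C)C)[C@](C)(O)CC[C@@H]2O | intermediate
19 | benzyl (1S,2S,5R,9S)-9-{2-[(tert-butyldimethylsilyl)oxy]ethyl}-2-hydroxy-5-methyl-7-oxo-6,8-dioxabicyclo[3.2.2]nonane-1-carboxylate | O=C(OCc1ccccc1)[C@@]23O[C@@H](CCO[Si](C)(C)C(C)(C)C)[C@@](C)(CC[C@@H]2O)OC3=O | intermediate
20 | benzyl (1S,2S,5R,9S)-2-[(tert-butyldimethylsilyl)oxy]-9-{2-[(tert-butyldimethylsilyl)oxy]ethyl}-5-methyl-7-oxo-6,8-dioxabicyclo[3.2.2]nonane-1-carboxylate | O=C(OCc1ccccc1)[C@@]23O[C@@H](CCO[Si](C)(C)C(C)(C)C)[C@@](C)(CC[C@@H]2O[Si](C)(C)C(C)(C)C)OC3=O | intermediate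
21 | (1S,2S,5R,9S)-2-[(tert-butyldimethylsilyl)oxy]-9-{2-[(tert-butyldimethylsilyl)oxy]ethyl}-5-methyl-7-oxo-6,8-dioxabicyclo[3.2.2]nonane-1-carboxylic acid | OC(=O)[C@@]12O[C@@H](CCO[Si](C)(C)C(C)(C)C)[C@@](C)(CC[C@@H]1O[Si](C)(C)C(C)(C)C)OC2=O | intermediate
22 | (1R,2S,5R,9S)-2-[(tert-butyldimethylsilyl)oxy]-9-{2-[(tert-butyldimethylsilyl)oxy]ethyl}-1-(hydroxymethyl)-5-methyl-6,8-dioxabicyclo[3.2.2]nonan-7-one | OC[C@@]12O[C@@H](CCO[Si](C)(C)C(C)(C)C)[C@@](C)(CC[C@@H]1O[Si](C)(C)C(C)(C)C)OC2=O | intermediate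
23 | (1S,2S,5R,9S)-2-[(tert-butyldimethylsilyl)oxy]-9-{2-[(tert-butyldimethylsilyl)oxy]ethyl}-5-methyl-7-oxo-6,8-dioxabicyclo[3.2.2]nonane-1-carbaldehyde | O=C[C@@]12O[C@@H](CCO[Si](C)(C)C(C)(C)C)[C@@](C)(CC[C@@H]1O[Si](C)(C)C(C)(C)C)OC2=O | intermediate
24 | (1R,2S,5R,9S)-2-[(tert-butyldimethylsilyl)oxy]-9-{2-[(tert-butyldimethylsilyl)oxy]ethyl}-1-ethenyl-5-methyl-6,8-dioxabicyclo[3.2.2]nonan-7-one | C=C[C@@]12O[C@@H](CCO[Si](C)(C)C(C)(C)C)[C@@](C)(CC[C@@H]1O[Si](C)(C)C(C)(C)C)OC2=O | intermediate
25 | (1R,2S,5R,9S)-2-[(tert-butyldimethylsilyl)oxy]-1-ethenyl-9-(2-hydroxyethyl)-5-methyl-6,8-dioxabicyclo[3.2.2]nonan-7-one | C=C[C@@]12O[C@@H](CCO)[C@@](C)(CC[C@@H]1O[Si](C)(C)C(C)(C)C)OC2=O | intermediate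
26 | (1R,2S,5R,9S)-2-[(tert-butyldimethylsilyl)oxy]-1-ethenyl-9-(2-iodoethyl)-5-methyl-6,8-dioxabicyclo[3.2.2]nonan-7-one | C=C[C@@]12O[C@@H](CCI)[C@@](C)(CC[C@@H]1O[Si](C)(C)C(C)(C)C)OC2=O | intermediate
27 | but-2-yn-1-ol | CC#CCO | starting material
28 | sodium 2,2-bis(2-methoxyethoxy)-3-methyl-2,5-dihydro-1,2-oxaaluminol-2-uide (cyclic Z-alkenylaluminate, not isolated) | CC1=CCO[Al-]1(OCCOC)OCCOC.[Na+] | intermediate
29 | (2Z)-3-iodobut-2-en-1-ol | C/C(I)=C/CO | intermediate
30 | tert-butyl{[(2Z)-3-iodobut-2-en-1-yl]oxy}dimethylsilane | C/C(I)=C/CO[Si](C)(C)C(C)(C)C | intermediate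
31 | {2-[(1R,2S,5R,9S)-2-[(tert-butyldimethylsilyl)oxy]-1-ethenyl-5-methyl-7-oxo-6,8-dioxabicyclo[3.2.2]nonan-9-yl]ethyl}zinc iodide (not isolated) | C=C[C@@]12O[C@@H](CC[Zn]I)[C@@](C)(CC[C@@H]1O[Si](C)(C)C(C)(C)C)OC2=O | intermediate
32 | (1R,2S,5R,9S)-2-[(tert-butyldimethylsilyl)oxy]-9-[(3Z)-5-[(tert-butyldimethylsilyl)oxy]-3-methylpent-3-en-1-yl]-1-ethenyl-5-methyl-6,8-dioxabicyclo[3.2.2]nonan-7-one | C=C[C@@]12O[C@@H](CC/C(C)=C\CO[Si](C)(C)C(C)(C)C)[C@@](C)(CC[C@@H]1O[Si](C)(C)C(C)(C)C)OC2=O | intermediate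
33 | prop-2-yn-1-ol | C#CCO | starting material
34 | 4-methyl-2,5-dihydro-1,2-oxamagnesole (cyclic Z-alkenylmagnesium alkoxide, not isolated) | CC1=C[Mg]OC1 | intermediate
35 | (2Z)-3-iodo-2-methylprop-2-en-1-ol | C/C(=C/I)CO | intermediate
36 | 9-{2-[(1R,2S,5R,9S)-2-[(tert-butyldimethylsilyl)oxy]-9-[(3Z)-5-[(tert-butyldimethylsilyl)oxy]-3-methylpent-3-en-1-yl]-5-methyl-7-oxo-6,8-dioxabicyclo[3.2.2]nonan-1-yl]ethyl}-9-borabicyclo[3.3.1]nonane (not isolated) | C1CC2CCCC(C1)B2CC[C@@]34O[C@@H](CC/C(C)=C\CO[Si](C)(C)C(C)(C)C)[C@@](C)(CC[C@@H]3O[Si](C)(C)C(C)(C)C)OC4=O | intermediate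
37 | (1R,2S,5R,9S)-2-[(tert-butyldimethylsilyl)oxy]-9-[(3Z)-5-[(tert-butyldimethylsilyl)oxy]-3-methylpent-3-en-1-yl]-1-[(3Z)-5-hydroxy-4-methylpent-3-en-1-yl]-5-methyl-6,8-dioxabicyclo[3.2.2]nonan-7-one | C/C(=C/CC[C@@]12O[C@@H](CC/C(C)=C\CO[Si](C)(C)C(C)(C)C)[C@@](C)(CC[C@@H]1O[Si](C)(C)C(C)(C)C)OC2=O)CO | intermediate
38 | (1R,2S,5R,9S)-2-hydroxy-1-[(3Z)-5-hydroxy-4-methylpent-3-en-1-yl]-9-[(3Z)-5-hydroxy-3-methylpent-3-en-1-yl]-5-methyl-6,8-dioxabicyclo[3.2.2]nonan-7-one | C/C(=C/CC[C@@]12O[C@@H](CC/C(C)=C\CO)[C@@](C)(CC[C@@H]1O)OC2=O)CO | target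

Total step count: 25.
Longest linear sequence: 21 steps (steps 1, 2, 4 to 19, 22, 24 and 25). Steps 3, 20, 21 and 23 prepare the diazomalonate and the two iodoalkenols.

Steps most likely to fail

Step 8 (enol triflate). The C20 enolate may expel the ring oxygen O7 from C6, an E1cB ring opening to an alkylidene malonate, or deprotonation may stray to the γ positions (C17, C8) and lead to the wrong dienyl triflate. The fallback avoids an enolate altogether and sets out from enone 11. Luche reduction (NaBH4, CeCl3·7H2O, MeOH, −40 °C) should give the C19 allylic alcohol F1 as a mixture of epimers. Acylation with methyl chloroformate and pyridine should give the allylic methyl carbonate F2. Zerovalent palladium (Pd(PPh3)4, dioxane, 80 °C) should then ionise the carbonate to the C16–C18–C19 π-allyl complex, which loses a C20 hydrogen at its less substituted end and delivers diene 14, where the route resumes.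

Step 12 (peroxide reduction and lactonisation). Acyl transfer to the tertiary C16 hydroxyl may be slow or incomplete under acid catalysis, and forcing it invites retro-aldol cleavage of the C6–C20 bond or dehydration at C16. The fallback makes ring closure irreversible under base. The zinc reduction is worked up so that diol 18 is isolated. The secondary C20 hydroxyl alone is then silylated (TBSOTf, 2,6-lutidine, CH2Cl2, −78 °C) to give the mono-silyl ether F3, in which retro-aldol cleavage is blocked. NaH in THF at 0 °C should convert the C16 hydroxyl into its alkoxide, which attacks the syn ester, expels benzyl oxide and gives silyl ether 20 directly.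

Step 6 (vinyl ketone). The Grignard reagent may also add to the chelating α-alkoxy esters, or act as a base and trigger loss of the C6 alkoxy group by β-elimination from the amide or the ketone. The fallback forms the ketone under neutral conditions and sets out from ether 7. Alkylation as in step 5, but with S-ethyl bromoethanethioate, should give the thioester F4. A copper-mediated, palladium-catalysed thioester–stannane ketone synthesis of the Liebeskind–Srogl type (CH2=CHSnBu3, Pd2(dba)3, tri(2-furyl)phosphine, CuO2PPh2, THF, 50 °C) should then deliver vinyl ketone 10.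

Further compounds
F1 | step 8 | dibenzyl (7S)-7-{2-[(tert-butyldimethylsilyl)oxy]ethyl}-4-hydroxy-6-methyl-3,4-dihydrooxepine-2,2(7H)-dicarboxylate (C19 epimers) | O=C(OCc1ccccc1)C2(C(=O)OCc3ccccc3)O[C@@H](CCO[Si](C)(C)C(C)(C)C)C(C)=CC(O)C2
F2 | step 8 | dibenzyl (7S)-7-{2-[(tert-butyldimethylsilyl)oxy]ethyl}-4-[(methoxycarbonyl)oxy]-6-methyl-3,4-dihydrooxepine-2,2(7H)-dicarboxylate (C19 epimers) | O=C(OCc1ccccc1)C2(C(=O)OCc3ccccc3)O[C@@H](CCO[Si](C)(C)C(C)(C)C)C(C)=CC(OC(=O)OC)C2
F3 | step 12 | dibenzyl (3S,6R,7S)-3-[(tert-butyldimethylsilyl)oxy]-7-{2-[(tert-butyldimethylsilyl)oxy]ethyl}-6-hydroxy-6-methyloxepane-2,2-dicarboxylate | O=C(OCc1ccccc1)C2(C(=O)OCc3ccccc3)O[C@@H](CCO[Si](C)(C)C(C)(C)C)[C@](C)(O)CC[C@@H]2O[Si](C)(C)C(C)(C)C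
F4 | step 6 | dibenzyl 2-{[(3S)-5-[(tert-butyldimethylsilyl)oxy]-2-methylpent-1-en-3-yl]oxy}-2-[2-(ethylsulfanyl)-2-oxoethyl]malonate | O=C(OCc1ccccc1)C(CC(=O)SCC)(O[C@@H](CCO[Si](C)(C)C(C)(C)C)C(C)=C)C(=O)OCc1ccccc1
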